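(The constants used here are invented; the run is a simulation.)

A small charge of solid substrate dissolves into a solution that the partner drains while it fills.

    solid substrate ⇌ starting material, rate k1*(cs1 - [starting material]) while solid is left; crystals form when [starting material] > cs1 (cs1 = 3.1 mM, k1 = 0.056 /s)
    starting material + partner ⇌ intermediate (K2 = 6500 /M, k2 = 4.1 /M/s)
    intermediate ⇌ product + by-product (K3 = 0.0031 M, k3 = 0.027 /s)

solid substrate 5.0 mM; partner 4.50 mM; time 80 s

* product at 80 s, in percent of the solid substrate charged
* concentration of starting material in solution at 20 s, in percent of saturation
* the change that raises the amount of product at 80 s, in percent of the solid substrate charged most ("none" if none brings more than 2 percentage points) (midnight / dusk / dawn / none)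
* amount of product at 80 s, in percent of the solid substrate charged, after midnight

- midnight: doubling the dissolution coefficient of step 1, all else as stated
- dusk: doubling the amount of partner, all else as stated
- dawn: doubling the solubility in step 1, all else as stated

**Drain ratio.** Per unit of concentration, the partner as charged removes starting material at 0.0185 /s, while the solid refills the gap to saturation at 0.056 /s. Dividing the first by the second makes time drop out and gives 0.329, the drain ratio. While solid lasts, starting material holds at the saturation share of the charge divided by one plus this ratio, which in this flask is 46.6% of the charge.

**Question reversed.** For faster dissolving to raise the held level as far as dawn, which doubles the solubility and so the level, the factor of one plus the ratio over one plus half the ratio has to reach 2, a value it nears for a ratio far above one and does not reach. This flask stands below one, so midnight raises the level by a factor of 1.14, less than the 2 of dawn.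

**Own reckoning.** Filling from empty at the coefficient plus the drain rate, the solution reaches 58.2% of saturation at 20 s. The return arrows are dropped, with the equilibrium constant of step 2 times partner at 29. At the held level the partner then falls in a pseudo-first-order way. Taking the lags of filling and of step 3 from the run leaves 29.5 s, which gives 22.1% product, and the same reckoning after midnight gives 28.8%. Partner lost over the whole run ranks dusk first.

**Forecast and run.** The forecast gave 21.5%, 59%, dusk and, below this reckoning, 25% after midnight, holding that “Step 1 stays far from saturation”. The simulation gives 22.3%, 58.7%, 26.0% and dusk, which gains 14 percentage points, against 7 points for dawn and 3.8 points for midnight.

**Ratio again.** At 80.0 s the flask has 4.89% of its solid and 52% of its partner left, so the ratio has fallen to 0.171, which gives a level of 53.0% of the charge, and starting material stands at 51.7%. The neighbour charged with 20 mM of solid substrate also keeps 52% of its partner, so the same ratio gives 13.2% of its larger charge, and its starting material stands at 12.9%.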